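**Retrosynthetic overview**

1. Target ⇒ 8-hydroxy core + (E)-4-silyloxy-2-methylbut-2-enoic acid (late esterification at O8, then desilylation).
2. Core ⇒ in one flask: C6–C7 bond and lactone C–O by allylboration/lactonization of a cis-epoxy aldehyde with a 2-(methoxycarbonyl)allylboronate, then C1=C10 by ring-closing metathesis.
3. Epoxy aldehyde (C1–C6, C15) ⇒ Sharpless epoxidation of a neryl-type (Z)-allylic alcohol built from but-2-yn-1-ol.
4. Allylboronate (C7–C14) ⇒ 4-silyloxy-ynoate from an asymmetric carbonyl-ene reaction of methyl 4-oxobut-2-ynoate with isobutylene (sets C8).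
5. Ring order: oxirane first (acyclic stage), then γ-lactone and ten-membered carbocycle together in the same operation.

Assumption: the SMILES is read as the (1(10)Z,4R,5S,6S,7R,8R) isomer (germacrane numbering: cis-4,5-epoxide, trans-fused 12,6-lactone); methyl 4-hydroxybut-2-ynoate, but-3-en-1-ylmagnesium bromide solution and (tert-butyldimethylsilyloxy)acetaldehyde are taken as commercial.

**Route**

Step 1
Reactants: 1 but-2-yn-1-ol
Product: 3 (Z)-3-iodobut-2-en-1-ol, via cyclic vinylalanate 2 (not isolated)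
Conditions: NaAlH2(OCH2CH2OCH3)2, THF, 0 °C to rt; then I2, −78 °C to 0 °C
Reagents that add atoms: iodine, SMILES [I][I]
Why: Hydroxyl-directed trans-hydroalumination of the propargylic alcohol places aluminium on C3 cis to the CH2O group (five-membered alanate 2), and iodinolysis with retention fixes the Z geometry that later becomes the cis-epoxide.

Step 2
Reactants: 3 (Z)-3-iodobut-2-en-1-ol; 4 but-3-en-1-ylmagnesium bromide
Product: 5 (Z)-3-methylhepta-2,6-dien-1-ol
Conditions: 4 (2.5 equiv), PdCl2(dppf) (3 mol %), THF, 0 °C to rt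
Reagents that add atoms: none
Why: Kumada–Corriu cross-coupling of the alkenyl iodide with the primary alkyl Grignard reagent proceeds with retention of olefin geometry (the first equivalent of 4 only deprotonates the hydroxyl), and the bidentate dppf ligand suppresses β-hydride elimination.

Step 3
Reactants: 5 (Z)-3-methylhepta-2,6-dien-1-ol
Product: 6 [(2S,3R)-3-(but-3-en-1-yl)-3-methyloxiran-2-yl]methanol
Conditions: Ti(OiPr)4 (10 mol %), L-(+)-diisopropyl tartrate (12 mol %), t-BuOOH, 4 Å molecular sieves, CH2Cl2, −20 °C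
Reagents that add atoms: tert-butyl hydroperoxide, SMILES CC(C)(C)OO
Why: Katsuki–Sharpless asymmetric epoxidation with L-(+)-tartrate epoxidizes the Z-allylic alcohol on the same face as nerol, giving the (2S,3R)-cis-epoxy alcohol and thereby C5 (S) and C4 (R) of the target, while the isolated terminal alkene is untouched.

Step 4
Reactants: 6 [(2S,3R)-3-(but-3-en-1-yl)-3-methyloxiran-2-yl]methanol
Product: 7 (2R,3R)-3-(but-3-en-1-yl)-3-methyloxirane-2-carbaldehyde
Conditions: TEMPO (10 mol %), PhI(OAc)2 (1.1 equiv), CH2Cl2, rt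
Reagents that add atoms: none
Why: Oxoammonium-mediated oxidation of the primary alcohol stops at the aldehyde under near-neutral conditions, so the epoxide and the α-stereocentre are not disturbed (the descriptor at C2 changes only through the priority rules).

Step 5
Reactants: 8 methyl 4-hydroxybut-2-ynoate
Product: 9 methyl 4-oxobut-2-ynoate
Conditions: Dess–Martin periodinane, CH2Cl2, 0 °C to rt; product used directly as a solution
Reagents that add atoms: none
Why: Dess–Martin oxidation converts the propargylic alcohol into the ynal without touching the ester or the triple bond.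

Step 6
Reactants: 9 methyl 4-oxobut-2-ynoate; 10 2-methylpropene (isobutylene)
Product: 11 methyl (R)-4-hydroxy-6-methylhept-6-en-2-ynoate
Conditions: (R)-BINOL (10 mol %), TiCl2(OiPr)2 (10 mol %), 4 Å molecular sieves, CH2Cl2, −30 °C, excess 10
Reagents that add atoms: none
Why: Lewis acid-catalysed asymmetric carbonyl-ene reaction of the glyoxylate-ene type, with the ynal acting as an alkynylogous glyoxylate, in which the (R)-BINOL–titanium complex shields one aldehyde face so that isobutylene adds to give the (R)-carbinol that becomes C8.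

Step 7
Reactants: 11 methyl (R)-4-hydroxy-6-methylhept-6-en-2-ynoate
Product: 12 methyl (R)-6-methyl-4-(triethylsilyloxy)hept-6-en-2-ynoate
Conditions: Et3SiCl, imidazole, CH2Cl2, 0 °C
Reagents that add atoms: chlorotriethylsilane, SMILES CC[Si](Cl)(CC)CC
Why: Standard silylation masks the propargylic hydroxyl as a poor leaving group so that the following vinyl-metal step does not eliminate to an allene, and the triethylsilyl ether can later be removed under near-neutral fluoride conditions.

Step 8
Reactants: 12 methyl (R)-6-methyl-4-(triethylsilyloxy)hept-6-en-2-ynoate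
Product: 14 methyl (2Z,4R)-6-methyl-2-[(4,4,5,5-tetramethyl-1,3,2-dioxaborolan-2-yl)methyl]-4-(triethylsilyloxy)hepta-2,6-dienoate, via α-alumino acrylate 13 (not isolated)
Conditions: i-Bu2AlH, HMPA, THF, 0 °C; then ICH2Bpin, 0 °C to rt
Reagents that add atoms: 2-(iodomethyl)-4,4,5,5-tetramethyl-1,3,2-dioxaborolane, SMILES ICB1OC(C)(C)C(C)(C)O1
Why: Conjugate syn-hydroalumination of the ynoate gives the α-aluminated acrylate 13, which is C-alkylated by the iodomethylboronate on the side of the β-hydrogen, so that C4 ends up cis to the ester (2Z), the geometry required for an anti-selective allylboration.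

Step 9
Reactants: 15 (tert-butyldimethylsilyloxy)acetaldehyde; 16 ethyl 2-(triphenylphosphoranylidene)propanoate
Product: 17 ethyl (E)-4-(tert-butyldimethylsilyloxy)-2-methylbut-2-enoate
Conditions: CH2Cl2, rt
Reagents that add atoms: none
Why: Wittig olefination with a stabilized ylide gives the (E)-trisubstituted enoate with high selectivity.

Step 10
Reactants: 17 ethyl (E)-4-(tert-butyldimethylsilyloxy)-2-methylbut-2-enoate
Product: 18 (E)-4-(tert-butyldimethylsilyloxy)-2-methylbut-2-enoic acid
Conditions: LiOH, THF/MeOH/H2O, rt; then 1 M HCl to pH 4 at 0 °C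
Reagents that add atoms: lithium hydroxide, SMILES [Li+].[OH-]
Why: Saponification of the ethyl ester leaves the primary silyl ether and the E-olefin intact, and cold acidification to pH 4 liberates the acid without desilylation.

Step 11
Reactants: 7 (2R,3R)-3-(but-3-en-1-yl)-3-methyloxirane-2-carbaldehyde; 14 methyl (2Z,4R)-6-methyl-2-[(4,4,5,5-tetramethyl-1,3,2-dioxaborolan-2-yl)methyl]-4-(triethylsilyloxy)hepta-2,6-dienoate
Product: 21 (1(10)Z,4R,5S,6S,7S,8R)-4,5-epoxy-8-(triethylsilyloxy)germacra-1(10),11(13)-dien-12,6-olide, via borate ester 19 (not isolated), via lactone diene 20 (not isolated)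
Conditions: toluene (1 M), 80 °C, 36 h; then dilute with toluene to 1 mM, second-generation Hoveyda–Grubbs catalyst (15 mol %), 1,4-benzoquinone (30 mol %), 100 °C, 12 h
Reagents that add atoms: none
Why: Proposed new method: a thermal tandem allylboration–lactonization is telescoped with ring-closing metathesis in one flask; the allylboronate (C8 trans to CH2B, an E-type crotyl reagent) adds through a chair transition state to the Felkin–Anh face of the epoxy aldehyde (anti to the epoxide C–O), setting C6 and, by the anti course, C7, with the C8 stereocentre matched (H-8 eclipsing the alkene, C9 anti to the forming bond), borate 19 then lactonizes to the trans-lactone 20 with loss of MeOBpin, and the ruthenium carbene formed at the terminal vinyl group closes C1=C10, the ten-membered ring favouring the less strained Z-trisubstituted olefin; the closest known reactions are the tandem allylboration/lactonization of 2-alkoxycarbonyl allylboronates with aldehydes and ring-closing metathesis to medium-ring cycloalkenes.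

Step 12
Reactants: 21 (1(10)Z,4R,5S,6S,7S,8R)-4,5-epoxy-8-(triethylsilyloxy)germacra-1(10),11(13)-dien-12,6-olide
Product: 22 (1(10)Z,4R,5S,6S,7R,8R)-4,5-epoxy-8-hydroxygermacra-1(10),11(13)-dien-12,6-olide
Conditions: Et3N·3HF, THF, rt
Reagents that add atoms: none
Why: Fluoride-mediated cleavage of the secondary triethylsilyl ether under buffered conditions leaves the epoxide, the α-methylene lactone and the Z-olefin untouched and avoids base-induced translactonization to the 12,8-lactone.

Step 13
Reactants: 22 (1(10)Z,4R,5S,6S,7R,8R)-4,5-epoxy-8-hydroxygermacra-1(10),11(13)-dien-12,6-olide; 18 (E)-4-(tert-butyldimethylsilyloxy)-2-methylbut-2-enoic acid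
Product: 23 (1(10)Z,4R,5S,6S,7R,8R)-8-[(E)-4-(tert-butyldimethylsilyloxy)-2-methylbut-2-enoyloxy]-4,5-epoxygermacra-1(10),11(13)-dien-12,6-olide
Conditions: DCC, DMAP (20 mol %), CH2Cl2, 0 °C to rt
Reagents that add atoms: none
Why: Steglich esterification (carbodiimide activation, DMAP acyl transfer) acylates the 8-hydroxyl with retention at C8, and the (E)-2-methylbut-2-enoate is the thermodynamically stable geometry and does not isomerize.

Step 14
Reactants: 23 (1(10)Z,4R,5S,6S,7R,8R)-8-[(E)-4-(tert-butyldimethylsilyloxy)-2-methylbut-2-enoyloxy]-4,5-epoxygermacra-1(10),11(13)-dien-12,6-olide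
Product: 24 (1(10)Z,4R,5S,6S,7R,8R)-4,5-epoxy-8-[(E)-4-hydroxy-2-methylbut-2-enoyloxy]germacra-1(10),11(13)-dien-12,6-olide (target)
Conditions: Et3N·3HF, MeCN, rt
Reagents that add atoms: none
Why: Fluoride cleaves the primary allylic silyl ether under near-neutral conditions that spare both esters, the epoxide and the α-methylene lactone, giving the target.

**Compound list**

1 | but-2-yn-1-ol | CC#CCO | starting material
2 | sodium 2,2-bis(2-methoxyethoxy)-3-methyl-2,5-dihydro-1,2-oxaaluminol-2-uide (cyclic vinylalanate) | CC1=CCO[Al-]1(OCCOC)OCCOC.[Na+] | intermediate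
3 | (Z)-3-iodobut-2-en-1-ol | C/C(I)=C/CO | intermediate
4 | but-3-en-1-ylmagnesium bromide | C=CCC[Mg]Br | starting material
5 | (Z)-3-methylhepta-2,6-dien-1-ol | C=CCC/C(C)=C\CO | intermediate
6 | [(2S,3R)-3-(but-3-en-1-yl)-3-methyloxiran-2-yl]methanol | OC[C@@H]1O[C@]1(C)CCC=C | intermediate
7 | (2R,3R)-3-(but-3-en-1-yl)-3-methyloxirane-2-carbaldehyde | O=C[C@@H]1O[C@]1(C)CCC=C | intermediate
8 | methyl 4-hydroxybut-2-ynoate | COC(=O)C#CCO | starting material
9 | methyl 4-oxobut-2-ynoate | COC(=O)C#CC=O | intermediate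
10 | 2-methylpropene (isobutylene) | CC(C)=C | starting material
11 | methyl (R)-4-hydroxy-6-methylhept-6-en-2-ynoate | COC(=O)C#C[C@H](O)CC(C)=C | intermediate
12 | methyl (R)-6-methyl-4-(triethylsilyloxy)hept-6-en-2-ynoate | COC(=O)C#C[C@H](O[Si](CC)(CC)CC)CC(C)=C | intermediate
13 | methyl (2E,4R)-2-(diisobutylalumanyl)-6-methyl-4-(triethylsilyloxy)hepta-2,6-dienoate | COC(=O)/C([Al](CC(C)C)CC(C)C)=C\[C@H](O[Si](CC)(CC)CC)CC(C)=C | intermediate
14 | methyl (2Z,4R)-6-methyl-2-[(4,4,5,5-tetramethyl-1,3,2-dioxaborolan-2-yl)methyl]-4-(triethylsilyloxy)hepta-2,6-dienoate | COC(=O)/C(CB1OC(C)(C)C(C)(C)O1)=C\[C@H](O[Si](CC)(CC)CC)CC(C)=C | intermediate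
15 | (tert-butyldimethylsilyloxy)acetaldehyde | CC(C)(C)[Si](C)(C)OCC=O | starting material
16 | ethyl 2-(triphenylphosphoranylidene)propanoate | CCOC(=O)C(C)=P(c1ccccc1)(c1ccccc1)c1ccccc1 | starting material
17 | ethyl (E)-4-(tert-butyldimethylsilyloxy)-2-methylbut-2-enoate | CCOC(=O)/C(C)=C/CO[Si](C)(C)C(C)(C)C | intermediate
18 | (E)-4-(tert-butyldimethylsilyloxy)-2-methylbut-2-enoic acid | OC(=O)/C(C)=C/CO[Si](C)(C)C(C)(C)C | intermediate
19 | methyl (3S,4S)-4-[(2S,3R)-3-(but-3-en-1-yl)-3-methyloxiran-2-yl]-2-methylidene-3-[(1R)-3-methyl-1-(triethylsilyloxy)but-3-en-1-yl]-4-[(4,4,5,5-tetramethyl-1,3,2-dioxaborolan-2-yl)oxy]butanoate (borate ester) | COC(=O)C(=C)[C@H]([C@H](O[Si](CC)(CC)CC)CC(C)=C)[C@H](OB1OC(C)(C)C(C)(C)O1)[C@@H]1O[C@]1(C)CCC=C | intermediate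
20 | (4S,5S)-5-[(2S,3R)-3-(but-3-en-1-yl)-3-methyloxiran-2-yl]-3-methylidene-4-[(1R)-3-methyl-1-(triethylsilyloxy)but-3-en-1-yl]oxolan-2-one (lactone diene) | C=C1C(=O)O[C@@H]([C@H]1[C@H](O[Si](CC)(CC)CC)CC(C)=C)[C@@H]1O[C@]1(C)CCC=C | intermediate
21 | (1(10)Z,4R,5S,6S,7S,8R)-4,5-epoxy-8-(triethylsilyloxy)germacra-1(10),11(13)-dien-12,6-olide | C=C1C(=O)O[C@H]2[C@H]1[C@H](O[Si](CC)(CC)CC)C/C(C)=C\CC[C@@]1(C)O[C@@H]21 | intermediate
22 | (1(10)Z,4R,5S,6S,7R,8R)-4,5-epoxy-8-hydroxygermacra-1(10),11(13)-dien-12,6-olide | C=C1C(=O)O[C@H]2[C@H]1[C@H](O)C/C(C)=C\CC[C@@]1(C)O[C@@H]21 | intermediate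
23 | (1(10)Z,4R,5S,6S,7R,8R)-8-[(E)-4-(tert-butyldimethylsilyloxy)-2-methylbut-2-enoyloxy]-4,5-epoxygermacra-1(10),11(13)-dien-12,6-olide | C=C1C(=O)O[C@H]2[C@H]1[C@H](OC(=O)/C(C)=C/CO[Si](C)(C)C(C)(C)C)C/C(C)=C\CC[C@@]1(C)O[C@@H]21 | intermediate
24 | (1(10)Z,4R,5S,6S,7R,8R)-4,5-epoxy-8-[(E)-4-hydroxy-2-methylbut-2-enoyloxy]germacra-1(10),11(13)-dien-12,6-olide | C=C1C(=O)O[C@H]2[C@H]1[C@H](OC(=O)/C(C)=C/CO)C/C(C)=C\CC[C@@]1(C)O[C@@H]21 | target

**Step count**

Total: 14 steps. Longest linear sequence: 8 steps (8 → 9 → 11 → 12 → 14 → 21 → 22 → 23 → 24; the branch 1 → 3 → 5 → 6 → 7 → 21 → 24 is equally long).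

**Steps most likely to fail**

Step 11 (one-flask allylboration/lactonization/ring-closing metathesis). The thermal allylboration may be too slow for the heat-sensitive epoxy aldehyde, and boron residues or the unpurified diene may spoil the ten-membered ring closure.

Step 8 (hydroalumination/borylmethylation). Risks are loss of olefin geometry at the aluminium allenoate stage and elimination of the silyloxy group to an allene. The fallback sets out from 12 and comes back at 14. A Pd(PPh3)4-catalysed syn-hydrostannation with Bu3SnH (THF, 0 °C) gives methyl (2E,4R)-6-methyl-2-(tributylstannyl)-4-(triethylsilyloxy)hepta-2,6-dienoate F1. Iododestannylation (I2, CH2Cl2, 0 °C) gives, with retention, methyl (2E,4R)-2-iodo-6-methyl-4-(triethylsilyloxy)hepta-2,6-dienoate F2. A Negishi coupling of F2 with (pinacolatoboryl)methylzinc iodide (made from ICH2Bpin and zinc dust; Pd(PPh3)4, THF, rt) then delivers 14 with the olefin geometry fixed by the cross-coupling instead of by an enolate-type alkylation.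

Step 6 (asymmetric ene reaction of the ynal). The ynal is labile and cannot chelate like a glyoxylate, so the enantioselectivity is uncertain. The fallback sets out from 10 and comes back at 12, setting C8 with the parent glyoxylate-ene reaction and building the ynoate afterwards. Ethyl glyoxylate and 10 react under (R)-BINOL/TiCl2(OiPr)2 catalysis (CH2Cl2, −30 °C) to give ethyl (R)-2-hydroxy-4-methylpent-4-enoate F3. Silylation (Et3SiCl, imidazole) gives ethyl (R)-4-methyl-2-(triethylsilyloxy)pent-4-enoate F4. Reduction with i-Bu2AlH (CH2Cl2, −78 °C) gives (R)-4-methyl-2-(triethylsilyloxy)pent-4-enal F5. Seyferth–Gilbert homologation with dimethyl (1-diazo-2-oxopropyl)phosphonate (K2CO3, MeOH, 0 °C) gives (R)-triethyl[(5-methylhex-5-en-1-yn-3-yl)oxy]silane F6. Lithiation (n-BuLi, THF, −78 °C) and trapping with methyl chloroformate gives 12.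

Further compounds
F1 | step 8 | methyl (2E,4R)-6-methyl-2-(tributylstannyl)-4-(triethylsilyloxy)hepta-2,6-dienoate | COC(=O)/C([Sn](CCCC)(CCCC)CCCC)=C\[C@H](O[Si](CC)(CC)CC)CC(C)=C
F2 | step 8 | methyl (2E,4R)-2-iodo-6-methyl-4-(triethylsilyloxy)hepta-2,6-dienoate | COC(=O)/C(I)=C\[C@H](O[Si](CC)(CC)CC)CC(C)=C
F3 | step 6 | ethyl (R)-2-hydroxy-4-methylpent-4-enoate | CCOC(=O)[C@H](O)CC(C)=C
F4 | step 6 | ethyl (R)-4-methyl-2-(triethylsilyloxy)pent-4-enoate | CCOC(=O)[C@H](O[Si](CC)(CC)CC)CC(C)=C
F5 | step 6 | (R)-4-methyl-2-(triethylsilyloxy)pent-4-enal | O=C[C@H](O[Si](CC)(CC)CC)CC(C)=C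
F6 | step 6 | (R)-triethyl[(5-methylhex-5-en-1-yn-3-yl)oxy]silane | C#C[C@H](O[Si](CC)(CC)CC)CC(C)=C
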